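Readings and results are calculated from invented constants; noise was put on by code.

**Late creep.** Late in the green run Z gains 9 percentage points of the L charged in 7.00 min, far less per minute than the 24% of its first 1.00 min. Among the suspects, J takes D to give X and E, X turns L into Z and returns J, and X can slip to Q. Each Z therefore leaves one E behind, and E pulls X back to J.

in all of them: D 0.525 M; J 42 mM
- ochre: L 0.29 M; run made earlier
- green: L 0.46 M; run made earlier
- flask: L 0.21 M; volume of the second phase over the first 1.0

| run | time / min | Z / % |
|---|---|---|
| ochre | 3.00 | 48 |
| ochre | 6.00 | 57 |
| ochre | 10.0 | 64 |
| ochre | 12.0 | 67 |
| green | 1.00 | 24 |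
| green | 2.00 | 33 |
| green | 5.00 | 43 |
| green | 12.0 | 52 |

(each reading ± 1.5 percentage points)

- percent here means L units held: one G counts as two
- in the second phase: D, E; everything else is in the first
- charges count per volume of the first phase; a concentration in a rate is the amount of a species over the volume of its own phase; every rate counts per litre of the first phase
- what was read earlier has a scatter of 1.5 percentage points, one standard deviation
- on the list of suspects stand: X <-> Q; J + D <-> X + E; 2 L -> G; L + X -> Z + J
- the earlier runs hold the two phases in the same ratio of volumes as the flask asked about
- no earlier run changes the charge of J; that part of a forecast is a guess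
- no earlier run changes the charge of D; that part of a forecast is a guess

- factor on the rate of making Z when 30% of the L are converted if D is charged twice over
- factor on the rate when 30% of the L are converted if J is charged at 200 mM instead

**Holding level.** Suppose J and D stay near balance with X and E (a pre-equilibrium), with Q in step with X. Held catalyst (X and Q) over J then equals a level over E. This is the holding level: the concentration of E, at fixed D, where held catalyst equals J. The rate of Z over L then goes as one over level plus E.

Dividing that quantity for two intervals removes time and the rate constant. The mean of the last readings, 59.5%, serves as the share of lost L that becomes Z. Taking E as Z, the green run's first two intervals then read 0.0473 M. This is a loose reading, since it rests on a gain of 9 points with a scatter of 1.5 points.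

**The reckoning.** In the flask at 30% conversion, the ochre run's last share puts Z at 0.0422 M. Since E is Z plus held catalyst h, h(Z + h) = B(c − h), with B the level and c the catalyst charged. That gives 18.4 mM, or 43.8% of the catalyst. At fixed L the rate follows h. Twice the D means twice the level, and my factor is 1.34. J at 200 mM gives my factor 3.38.

**The result.** The forecast gives 1.3 and 3.3, a little lower than mine on both, holding that “the extra E limits the gain”. The flask gives 1.42 and 3.56.

    X ⇌ Q (K = 0.860, k = 0.0193 s⁻¹)
    J + D ⇌ X + E (K = 0.0820, k = 0.565 M⁻¹ s⁻¹)
    2 L → G (k = 0.00945 M⁻¹ s⁻¹)
    L + X → Z + J (k = 0.596 M⁻¹ s⁻¹)

**Same split.** In the flask, J has a half-life of 2.8 s by the forward step alone at 0.866 min, far shorter than the 3.4 min of L by its step with X at 10.0 min. At 5.00 min in the flask, held catalyst times E (the D lost) over J stands at 0.0579 M. With J at 200 mM, the level read as 0.0473 M gave 3.38, and the flask with that charge stands at 3.56, with Q at 4.57% of its catalyst.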